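**Plan**

- Retrosynthesis: the three phenols are unmasked last (MOM ethers). The pyranone ring is then opened at two bonds at once, O1–C2 and C4–C4a, giving an aryl cinnamate in which the C4 acyl carbon hangs on O1 and C4a carries iodine. The ester is cut into an ortho-iodophenol (ring A) and a cinnamic acid (ring B with C2–C4).
- Enabling feature: the C4 carbonyl sits on C4a, ortho to the ring oxygen O1 on C8a, and C2 is the β-carbon of that aryl ketone. The heterocycle is therefore an ortho-acylphenol added across a cinnamoyl C=C, and the aryl ester (O1–C4) is one 1,3-acyl shift away from the ketone (C4a–C4).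
- Ring A (prenyl at C6 between O5 and O7, O1 para to it) is mirror-symmetric as 3,5-bis(MOM-oxy)-4-prenylphenol. Both carbons ortho to O1 are equivalent, so a 6- versus 8-prenyl mixture cannot arise.
- Forward order: ring A from phloroglucinol (mono-silylation, MOM, ortho-lithiation/prenylation, desilylation, iodination); ring B acid from 3,5-dibromo-4-hydroxybenzaldehyde (MOM, double Stille prenylation, Doebner); esterification; one-flask closure of the pyranone ring; deprotection.
- Stereochemistry: the only stereocentre, C2 (R, the antipode of the usual natural 2S series), is set in the ring-closing event by a cinchona amine–thiourea catalyst. The acidic deprotection does not touch it.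

Key step: step 10

Assumption: the sense of induction of the cinchona thiourea on this substrate cannot be fixed in advance; the route is written for whichever pseudoenantiomer gives the (2R) product.

**Route**

Step 1
Reactants: 1 benzene-1,3,5-triol (phloroglucinol)
Product: 2 5-[(triisopropylsilyl)oxy]benzene-1,3-diol
Conditions: 1 (3 equiv), TIPSCl (1 equiv), imidazole, DMF, 0 °C → rt
Reagents that add atoms: triisopropylsilyl chloride, CC(C)[Si](Cl)(C(C)C)C(C)C
Why: Silyl ether formation on a C3-symmetric triol is statistical, and with the cheap triol in threefold excess and a bulky silyl chloride the mono-ether should dominate, the unreacted triol being removed by aqueous extraction.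

Step 2
Reactants: 2 5-[(triisopropylsilyl)oxy]benzene-1,3-diol
Product: 3 [3,5-bis(methoxymethoxy)phenoxy]triisopropylsilane
Conditions: MOMCl, i-Pr2NEt, CH2Cl2, 0 °C → rt
Reagents that add atoms: chloromethyl methyl ether, COCCl
Why: Base-mediated O-alkylation (MOM ether formation) of the two remaining equivalent phenols; the aryl TIPS ether is inert to amine base and MOMCl.

Step 3
Reactants: 3 [3,5-bis(methoxymethoxy)phenoxy]triisopropylsilane; 4 1-bromo-3-methylbut-2-ene (prenyl bromide)
Product: 6 [3,5-bis(methoxymethoxy)-4-(3-methylbut-2-en-1-yl)phenoxy]triisopropylsilane, via aryllithium 5 (not isolated)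
Conditions: n-BuLi, TMEDA, THF, 0 °C; then CuI (10 mol%), 4, −78 °C → rt
Reagents that add atoms: none
Why: Directed ortho-metalation, in which the C–H flanked by the two OMOM groups is the most acidic and doubly chelated site (the positions next to the bulky OTIPS are not), followed by copper-catalysed SN2 alkylation of aryllithium 5 with the primary allylic bromide to give the linear prenyl arene.

Step 4
Reactants: 6 [3,5-bis(methoxymethoxy)-4-(3-methylbut-2-en-1-yl)phenoxy]triisopropylsilane
Product: 7 3,5-bis(methoxymethoxy)-4-(3-methylbut-2-en-1-yl)phenol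
Conditions: TBAF, AcOH (1:1), THF, 0 °C → rt
Reagents that add atoms: none
Why: Fluoride-induced Si–O cleavage of the aryl silyl ether under acetic acid buffering, which leaves the MOM ethers and the prenyl group untouched.

Step 5
Reactants: 7 3,5-bis(methoxymethoxy)-4-(3-methylbut-2-en-1-yl)phenol
Product: 8 2-iodo-3,5-bis(methoxymethoxy)-4-(3-methylbut-2-en-1-yl)phenol
Conditions: NIS (1.0 equiv), CH2Cl2, −20 °C, dark
Reagents that add atoms: N-iodosuccinimide, O=C1CCC(=O)N1I
Why: Electrophilic aromatic iodination: the two free ring positions are equivalent by symmetry and activated by the ortho-OH and a para-OMOM, so one equivalent of NIS at low temperature should give the mono-iodide faster than it attacks the trisubstituted alkene.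

Step 6
Reactants: 9 3,5-dibromo-4-hydroxybenzaldehyde
Product: 10 3,5-dibromo-4-(methoxymethoxy)benzaldehyde
Conditions: MOMCl, i-Pr2NEt, DMF, 0 °C → rt
Reagents that add atoms: chloromethyl methyl ether, COCCl
Why: MOM ether formation on the acidic 2,6-dibromophenol, which masks the phenol for the cross-coupling and organolithium steps.

Step 7
Reactants: 10 3,5-dibromo-4-(methoxymethoxy)benzaldehyde; 11 tributyl(3-methylbut-2-en-1-yl)stannane
Product: 13 4-(methoxymethoxy)-3,5-bis(3-methylbut-2-en-1-yl)benzaldehyde, via monoprenylated bromoaldehyde 12 (not isolated)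
Conditions: 11 (2.5 equiv), Pd(PPh3)4 (5 mol%), DMF, 100 °C
Reagents that add atoms: none
Why: Twofold Migita–Kosugi–Stille coupling of the aryl bromides with the allylstannane, in which reductive elimination from the allylpalladium intermediate at its less substituted terminus should give the linear prenyl groups while the aldehyde is tolerated.

Step 8
Reactants: 13 4-(methoxymethoxy)-3,5-bis(3-methylbut-2-en-1-yl)benzaldehyde; 14 propanedioic acid (malonic acid)
Product: 16 (2E)-3-[4-(methoxymethoxy)-3,5-bis(3-methylbut-2-en-1-yl)phenyl]prop-2-enoic acid, via arylidenemalonic acid 15 (not isolated)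
Conditions: pyridine, piperidine (cat.), 90 °C
Reagents that add atoms: none
Why: Knoevenagel–Doebner condensation, in which arylidenemalonic acid 15 decarboxylates in hot pyridine to the thermodynamically preferred (E)-cinnamic acid.

Step 9
Reactants: 8 2-iodo-3,5-bis(methoxymethoxy)-4-(3-methylbut-2-en-1-yl)phenol; 16 (2E)-3-[4-(methoxymethoxy)-3,5-bis(3-methylbut-2-en-1-yl)phenyl]prop-2-enoic acid
Product: 17 2-iodo-3,5-bis(methoxymethoxy)-4-(3-methylbut-2-en-1-yl)phenyl (2E)-3-[4-(methoxymethoxy)-3,5-bis(3-methylbut-2-en-1-yl)phenyl]prop-2-enoate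
Conditions: DIC, DMAP (cat.), CH2Cl2, 0 °C → rt
Reagents that add atoms: none
Why: Steglich esterification (carbodiimide activation, DMAP acyl transfer) should couple the hindered ortho-iodophenol under neutral conditions that spare the MOM ethers.

Step 10
Reactants: 17 2-iodo-3,5-bis(methoxymethoxy)-4-(3-methylbut-2-en-1-yl)phenyl (2E)-3-[4-(methoxymethoxy)-3,5-bis(3-methylbut-2-en-1-yl)phenyl]prop-2-enoate
Product: 21 (2R)-5,7-bis(methoxymethoxy)-2-[4-(methoxymethoxy)-3,5-bis(3-methylbut-2-en-1-yl)phenyl]-6-(3-methylbut-2-en-1-yl)-2,3-dihydro-4H-chromen-4-one, via aryllithium 18 (not isolated), via lithium chalcone phenoxide 19 (not isolated), via 2'-hydroxychalcone 20 (not isolated)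
Conditions: n-BuLi (1.05 equiv), PhMe/Et2O 4:1, −78 → −40 °C; AcOH (1.0 equiv); then quinine- or quinidine-derived (9-amino-9-deoxy-9-epi) 3,5-bis(trifluoromethyl)phenyl thiourea (10 mol%; the pseudoenantiomer that delivers 21), −20 °C
Reagents that add atoms: none
Why: Proposed new method: n-BuLi should exchange the iodine on the ring carbon ortho to the ester oxygen faster than it adds to the cinnamate, and aryllithium 18 then attacks its own ester carbonyl through a four-membered transition state (1,3 O→C acyl shift) to give the chelated lithium phenoxide 19, so that the C4–C4a bond can form only at the carbon that carried iodine. One equivalent of AcOH frees 2'-hydroxychalcone 20, and the amine–thiourea closes the pyranone ring by 6-endo-trig oxa-Michael addition of that phenol oxygen to the β-carbon, which forms O1–C2. The closest known reaction types are the metal–halogen-exchange-induced anionic Fries shift of ortho-haloaryl esters and the organocatalytic biomimetic cyclization of 2'-hydroxychalcones to flavanones; new is their union in one flask on a cinnamate ester that leads to a 6'-alkoxychalcone in the presence of lithium salts. The C2 stereocentre is controlled by the catalyst alone: the quinuclidine deprotonates and holds the phenol while the thiourea hydrogen-bonds the enone carbonyl, so that oxygen is delivered to one enantiotopic face of the β-carbon to give the 2R configuration. The step needs acyl shift in preference to conjugate addition of the aryllithium (the carbonyl carbon lies three atoms from the carbanion, whereas the β-carbon is reached only from the disfavoured ester rotamer), a single mode of ring closure (the phenol released from the ester is the only free ortho oxygen, the other being a MOM ether, which places the prenyl group at C6), and kinetic enantiocontrol over a reversible closure (low temperature, non-polar medium, quench as soon as conversion is complete).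

Step 11
Reactants: 21 (2R)-5,7-bis(methoxymethoxy)-2-[4-(methoxymethoxy)-3,5-bis(3-methylbut-2-en-1-yl)phenyl]-6-(3-methylbut-2-en-1-yl)-2,3-dihydro-4H-chromen-4-one
Product: 22 (2R)-5,7-dihydroxy-2-[4-hydroxy-3,5-bis(3-methylbut-2-en-1-yl)phenyl]-6-(3-methylbut-2-en-1-yl)-2,3-dihydro-4H-chromen-4-one
Conditions: HCl (3 M aq, cat.), MeOH/THF, 40 °C; neutral work-up
Reagents that add atoms: none
Why: Acid-catalysed methanolysis of the three aryl MOM acetals; C2 is not α to the carbonyl and an acidic medium avoids the base-induced ring opening to the chalcone, so the (R) configuration should be kept.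

**Compound list**

1 | benzene-1,3,5-triol (phloroglucinol) | Oc1cc(O)cc(O)c1 | starting material
2 | 5-[(triisopropylsilyl)oxy]benzene-1,3-diol | CC(C)[Si](Oc1cc(O)cc(O)c1)(C(C)C)C(C)C | intermediate
3 | [3,5-bis(methoxymethoxy)phenoxy]triisopropylsilane | COCOc1cc(OCOC)cc(O[Si](C(C)C)(C(C)C)C(C)C)c1 | intermediate
4 | 1-bromo-3-methylbut-2-ene (prenyl bromide) | CC(C)=CCBr | starting material
5 | [2,6-bis(methoxymethoxy)-4-(triisopropylsilyloxy)phenyl]lithium | [Li]c1c(OCOC)cc(O[Si](C(C)C)(C(C)C)C(C)C)cc1OCOC | intermediate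
6 | [3,5-bis(methoxymethoxy)-4-(3-methylbut-2-en-1-yl)phenoxy]triisopropylsilane | COCOc1cc(O[Si](C(C)C)(C(C)C)C(C)C)cc(OCOC)c1CC=C(C)C | intermediate
7 | 3,5-bis(methoxymethoxy)-4-(3-methylbut-2-en-1-yl)phenol | COCOc1cc(O)cc(OCOC)c1CC=C(C)C | intermediate
8 | 2-iodo-3,5-bis(methoxymethoxy)-4-(3-methylbut-2-en-1-yl)phenol | COCOc1cc(O)c(I)c(OCOC)c1CC=C(C)C | intermediate
9 | 3,5-dibromo-4-hydroxybenzaldehyde | O=Cc1cc(Br)c(O)c(Br)c1 | starting material
10 | 3,5-dibromo-4-(methoxymethoxy)benzaldehyde | COCOc1c(Br)cc(C=O)cc1Br | intermediate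
11 | tributyl(3-methylbut-2-en-1-yl)stannane | CCCC[Sn](CCCC)(CCCC)CC=C(C)C | starting material
12 | 3-bromo-4-(methoxymethoxy)-5-(3-methylbut-2-en-1-yl)benzaldehyde | COCOc1c(Br)cc(C=O)cc1CC=C(C)C | intermediate
13 | 4-(methoxymethoxy)-3,5-bis(3-methylbut-2-en-1-yl)benzaldehyde | COCOc1c(CC=C(C)C)cc(C=O)cc1CC=C(C)C | intermediate
14 | propanedioic acid (malonic acid) | OC(=O)CC(=O)O | starting material
15 | 2-{[4-(methoxymethoxy)-3,5-bis(3-methylbut-2-en-1-yl)phenyl]methylidene}propanedioic acid | COCOc1c(CC=C(C)C)cc(C=C(C(=O)O)C(=O)O)cc1CC=C(C)C | intermediate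
16 | (2E)-3-[4-(methoxymethoxy)-3,5-bis(3-methylbut-2-en-1-yl)phenyl]prop-2-enoic acid | COCOc1c(CC=C(C)C)cc(/C=C/C(=O)O)cc1CC=C(C)C | intermediate
17 | 2-iodo-3,5-bis(methoxymethoxy)-4-(3-methylbut-2-en-1-yl)phenyl (2E)-3-[4-(methoxymethoxy)-3,5-bis(3-methylbut-2-en-1-yl)phenyl]prop-2-enoate | COCOc1cc(OC(=O)/C=C/c2cc(CC=C(C)C)c(OCOC)c(CC=C(C)C)c2)c(I)c(OCOC)c1CC=C(C)C | intermediate
18 | 2-lithio-3,5-bis(methoxymethoxy)-4-(3-methylbut-2-en-1-yl)phenyl (2E)-3-[4-(methoxymethoxy)-3,5-bis(3-methylbut-2-en-1-yl)phenyl]prop-2-enoate | COCOc1cc(OC(=O)/C=C/c2cc(CC=C(C)C)c(OCOC)c(CC=C(C)C)c2)c([Li])c(OCOC)c1CC=C(C)C | intermediate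
19 | lithium 3,5-bis(methoxymethoxy)-2-{(2E)-3-[4-(methoxymethoxy)-3,5-bis(3-methylbut-2-en-1-yl)phenyl]prop-2-enoyl}-4-(3-methylbut-2-en-1-yl)phenoxide | COCOc1cc(O[Li])c(C(=O)/C=C/c2cc(CC=C(C)C)c(OCOC)c(CC=C(C)C)c2)c(OCOC)c1CC=C(C)C | intermediate
20 | (2E)-1-[6-hydroxy-2,4-bis(methoxymethoxy)-3-(3-methylbut-2-en-1-yl)phenyl]-3-[4-(methoxymethoxy)-3,5-bis(3-methylbut-2-en-1-yl)phenyl]prop-2-en-1-one | COCOc1cc(O)c(C(=O)/C=C/c2cc(CC=C(C)C)c(OCOC)c(CC=C(C)C)c2)c(OCOC)c1CC=C(C)C | intermediate
21 | (2R)-5,7-bis(methoxymethoxy)-2-[4-(methoxymethoxy)-3,5-bis(3-methylbut-2-en-1-yl)phenyl]-6-(3-methylbut-2-en-1-yl)-2,3-dihydro-4H-chromen-4-one | CC(C)=CCc1cc([C@H]2CC(=O)c3c(cc(OCOC)c(CC=C(C)C)c3OCOC)O2)cc(CC=C(C)C)c1OCOC | intermediate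
22 | (2R)-5,7-dihydroxy-2-[4-hydroxy-3,5-bis(3-methylbut-2-en-1-yl)phenyl]-6-(3-methylbut-2-en-1-yl)-2,3-dihydro-4H-chromen-4-one | CC(C)=CCc1cc([C@H]2CC(=O)c3c(cc(O)c(CC=C(C)C)c3O)O2)cc(CC=C(C)C)c1O | target

**Step count**

Total: 11 steps. Longest linear sequence: 8 steps (steps 1–5, 9, 10, 11).

**Steps most likely to fail**

1. Step 10. The alkyllithium may add to the unsaturated ester, or the aryllithium may add in conjugate fashion instead of shifting the acyl group. In the salt-containing medium the ring may also close by an uncatalysed, racemic pathway, or the product may lose enantiopurity through reversible ring opening. The fallback uses known chemistry only; it sets out from iodophenol 8 (with aldehyde 13) and comes back at 21. Stille coupling of 8 with tributyl(1-ethoxyvinyl)stannane (Pd(PPh3)4, toluene, 90 °C) should give 2-(1-ethoxyethenyl)-3,5-bis(methoxymethoxy)-4-(3-methylbut-2-en-1-yl)phenol F1. Brief treatment with dilute aqueous HCl in THF at 0 °C hydrolyses it to 1-[6-hydroxy-2,4-bis(methoxymethoxy)-3-(3-methylbut-2-en-1-yl)phenyl]ethan-1-one F2. Claisen–Schmidt condensation of F2 with aldehyde 13 (KOH, EtOH/H2O, rt) gives chalcone 20, now isolated. NaOAc in EtOH at reflux closes it under thermodynamic control to racemic 5,7-bis(methoxymethoxy)-2-[4-(methoxymethoxy)-3,5-bis(3-methylbut-2-en-1-yl)phenyl]-6-(3-methylbut-2-en-1-yl)-2,3-dihydro-4H-chromen-4-one F3. Kinetic resolution by asymmetric transfer hydrogenation (Cp*RhCl(TsDPEN), HCO2H/Et3N, EtOAc, rt), with the catalyst enantiomer that reduces the (2S)-ketone faster, converts that enantiomer into (2S,4S)-5,7-bis(methoxymethoxy)-2-[4-(methoxymethoxy)-3,5-bis(3-methylbut-2-en-1-yl)phenyl]-6-(3-methylbut-2-en-1-yl)-3,4-dihydro-2H-chromen-4-ol F4. The unreacted (2R)-ketone 21 is separated by chromatography.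

2. Step 7. Coupling may occur through the γ-terminus of the allyl unit (reverse-prenyl groups), palladium hydride may move the prenyl double bond into conjugation with the ring, and the second coupling may stall at the hindered bromide. The fallback sets out from 10 and comes back at 13. Acetalization (HC(OMe)3, PPTS, MeOH) gives 1,3-dibromo-5-(dimethoxymethyl)-2-(methoxymethoxy)benzene F5. Br/Li exchange (n-BuLi, THF, −78 °C), transmetalation with CuBr·SMe2 and alkylation with prenyl bromide 4 give 1-bromo-5-(dimethoxymethyl)-2-(methoxymethoxy)-3-(3-methylbut-2-en-1-yl)benzene F6. The same exchange/alkylation sequence on F6 gives 5-(dimethoxymethyl)-2-(methoxymethoxy)-1,3-bis(3-methylbut-2-en-1-yl)benzene F7. PPTS in wet acetone at rt then releases aldehyde 13 without cleaving the aryl MOM ether.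

3. Step 11. A prenyl group may cyclize under acid onto the neighbouring freed phenol (chroman formation), the prenyl double bonds may be hydrated, and prolonged heating may cause partial racemization through acid-mediated ring opening. The fallback sets out from 21 and comes back at 22. TMSOTf and 2,2'-bipyridyl in CH2Cl2 at 0 °C convert the aryl MOM ethers into aryl silyl ethers under non-protic conditions, giving (2R)-5,7-bis(trimethylsilyloxy)-2-[3,5-bis(3-methylbut-2-en-1-yl)-4-(trimethylsilyloxy)phenyl]-6-(3-methylbut-2-en-1-yl)-2,3-dihydro-4H-chromen-4-one F8. Solvolysis of F8 in MeOH with a trace of citric acid at rt gives 22.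

**Further compounds**

F1 | step 10 | 2-(1-ethoxyethenyl)-3,5-bis(methoxymethoxy)-4-(3-methylbut-2-en-1-yl)phenol | CCOC(=C)c1c(O)cc(OCOC)c(CC=C(C)C)c1OCOC
F2 | step 10 | 1-[6-hydroxy-2,4-bis(methoxymethoxy)-3-(3-methylbut-2-en-1-yl)phenyl]ethan-1-one | CC(=O)c1c(O)cc(OCOC)c(CC=C(C)C)c1OCOC
F3 | step 10 | racemic 5,7-bis(methoxymethoxy)-2-[4-(methoxymethoxy)-3,5-bis(3-methylbut-2-en-1-yl)phenyl]-6-(3-methylbut-2-en-1-yl)-2,3-dihydro-4H-chromen-4-one | CC(C)=CCc1cc(C2CC(=O)c3c(cc(OCOC)c(CC=C(C)C)c3OCOC)O2)cc(CC=C(C)C)c1OCOC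
F4 | step 10 | (2S,4S)-5,7-bis(methoxymethoxy)-2-[4-(methoxymethoxy)-3,5-bis(3-methylbut-2-en-1-yl)phenyl]-6-(3-methylbut-2-en-1-yl)-3,4-dihydro-2H-chromen-4-ol | CC(C)=CCc1cc([C@@H]2C[C@H](O)c3c(cc(OCOC)c(CC=C(C)C)c3OCOC)O2)cc(CC=C(C)C)c1OCOC
F5 | step 7 | 1,3-dibromo-5-(dimethoxymethyl)-2-(methoxymethoxy)benzene | COCOc1c(Br)cc(C(OC)OC)cc1Br
F6 | step 7 | 1-bromo-5-(dimethoxymethyl)-2-(methoxymethoxy)-3-(3-methylbut-2-en-1-yl)benzene | COCOc1c(Br)cc(C(OC)OC)cc1CC=C(C)C
F7 | step 7 | 5-(dimethoxymethyl)-2-(methoxymethoxy)-1,3-bis(3-methylbut-2-en-1-yl)benzene | COCOc1c(CC=C(C)C)cc(C(OC)OC)cc1CC=C(C)C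
F8 | step 11 | (2R)-5,7-bis(trimethylsilyloxy)-2-[3,5-bis(3-methylbut-2-en-1-yl)-4-(trimethylsilyloxy)phenyl]-6-(3-methylbut-2-en-1-yl)-2,3-dihydro-4H-chromen-4-one | CC(C)=CCc1cc([C@H]2CC(=O)c3c(cc(O[Si](C)(C)C)c(CC=C(C)C)c3O[Si](C)(C)C)O2)cc(CC=C(C)C)c1O[Si](C)(C)C
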